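**Retrosynthetic overview**
1. The strategy rests on C5 of the oxolane ring (O1–C2–C3–C4–C5): it is an allylic ether carbon bonded to the E C6=C7 alkene, so the O1–C5 bond, the C5 centre and that alkene are made together by 1,3-transposition of a (7R) allylic alcohol (C5=C6, C7–OH) with the C2 hydroxyl as nucleophile; this closes the only ring (step 9).
2. The open-chain precursor is cut at C5=C6 (cross-metathesis) into methyl (2R,3R)-3-silyloxy-2-hydroxyhex-5-enoate (C1–C5, from (S)-glyceraldehyde acetonide by anti allylation and C1 oxidation) and monosilylated (R)-but-3-ene-1,2-diol (C6–C8).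
3. The hexaene is cut at C8=C9 (Horner–Wadsworth–Emmons, HWE) into the C8 enal and a C9–C24 tetraenyl phosphonate that carries the 18,19-dione masked as a bis(triethylsilyl) diol.
4. The phosphonate comes from L-threitol acetonide (C17–C20), (R)-2-methylbutan-1-ol (C21–C24, Julia–Kocienski at C20=C21), a formylmethylene ylide (C15–C16) and a hexadienyl bisphosphonate (C9–C14).
5. End game: removal of the triethylsilyl groups, ester hydrolysis, diol-to-dione oxidation, final desilylation.

Key step: step 9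

Assumption: (R)-2-methylbutan-1-ol is taken as purchasable in high enantiomeric purity; the C18/C19 carbinols are carried as the (S,S) pair only for convenience, since both centres are erased in step 27.
Abbreviations: TBS = tert-butyldimethylsilyl, TBDPS = tert-butyldiphenylsilyl, TES = triethylsilyl, PT = 1-phenyl-1H-tetrazol-5-yl. Locants C1–C24 are those of the target, counted from the carboxyl carbon.

**C1–C8 fragment**

Step 1
Reactants: 1 (R)-solketal
Product: 2 (S)-glyceraldehyde acetonide
Conditions: (COCl)2, DMSO, CH2Cl2, −78 °C; Et3N, −78 to 0 °C; used crude at once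
Reagents that add atoms: none
Why: Swern oxidation of the primary carbinol at low temperature should give the configurationally labile alpha-alkoxy aldehyde without epimerisation.

Step 2
Reactants: 2 (S)-glyceraldehyde acetonide; 3 allyl bromide
Product: 5 (1R)-1-[(4S)-2,2-dimethyl-1,3-dioxolan-4-yl]but-3-en-1-ol, via allylzinc bromide 4 (not isolated)
Conditions: Zn dust, THF/sat. aq. NH4Cl, 0 °C to rt
Reagents that add atoms: none
Why: Barbier allylation adds under Felkin–Anh (non-chelation) control anti to the dioxolane C–O bond, so the anti carbinol of R configuration (the future C3) should predominate; the minor syn isomer is removed by chromatography.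

Step 3
Reactants: 5 anti homoallylic alcohol
Product: 6 TBS ether of 5 (tert-butyl{[(1R)-1-[(4S)-2,2-dimethyl-1,3-dioxolan-4-yl]but-3-en-1-yl]oxy}dimethylsilane)
Conditions: TBSCl, imidazole, DMF, rt
Reagents that add atoms: tert-butyldimethylsilyl chloride, CC(C)(C)[Si](C)(C)Cl
Why: Standard imidazole-mediated silylation of the secondary carbinol installs the C3 protecting group that is carried to the last step.

Step 4
Reactants: 6 TBS ether
Product: 7 (2S,3R)-3-(TBSO)hex-5-ene-1,2-diol
Conditions: AcOH/H2O (4:1), rt to 40 °C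
Reagents that add atoms: none
Why: Acid hydrolysis of the terminal isopropylidene acetal is much faster than loss of a secondary TBS ether in aqueous acetic acid.

Step 5
Reactants: 7 diol
Product: 9 (2R,3R)-3-(TBSO)-2-hydroxyhex-5-enoic acid, via alpha-hydroxy aldehyde 8 (not isolated)
Conditions: TEMPO (10 mol%), NaOCl (cat.), NaClO2, MeCN/phosphate buffer pH 6.7, 35 °C
Reagents that add atoms: sodium chlorite, [Na+].[O-]Cl=O
Why: Nitroxyl-catalysed oxidation takes the unhindered primary carbinol to the aldehyde, and chlorite oxidises it on (Pinnick-type) faster than the secondary C2 hydroxyl reacts; the near-neutral buffer should leave C2, the alkene and the silyl ether untouched.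

Step 6
Reactants: 9 hydroxy acid
Product: 10 methyl (2R,3R)-3-(TBSO)-2-hydroxyhex-5-enoate
Conditions: Me3SiCHN2, toluene/MeOH (4:1), 0 °C
Reagents that add atoms: (trimethylsilyl)diazomethane, C[Si](C)(C)C=[N+]=[N-]
Why: Diazoalkane esterification is selective for the carboxylic acid over the alpha-hydroxyl and cannot epimerise C2.

Step 7
Reactants: 11 (R)-but-3-ene-1,2-diol
Product: 12 (2R)-1-(TBDPSO)but-3-en-2-ol
Conditions: TBDPSCl (1.05 equiv), imidazole, CH2Cl2, 0 °C
Reagents that add atoms: tert-butyldiphenylsilyl chloride, CC(C)(C)[Si](Cl)(c1ccccc1)c1ccccc1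
Why: The bulky silyl chloride reacts at the primary hydroxyl far faster than at the secondary allylic one (selective monosilylation), leaving the (R) carbinol free.

Step 8
Reactants: 10 hydroxy ester; 12 silylated butenol (3 equiv)
Product: 13 methyl (2R,3R,5E,7R)-3-(TBSO)-8-(TBDPSO)-2,7-dihydroxyoct-5-enoate
Conditions: second-generation Hoveyda–Grubbs catalyst RuCl2(H2IMes)(=CH–C6H4-2-OiPr) (5 mol%), CH2Cl2, 40 °C
Reagents that add atoms: none
Why: Olefin cross-metathesis between the unhindered homoallylic alkene and the slowly homodimerising secondary allylic alcohol (in excess) should give the E C5=C6 alkene under thermodynamic control without touching a stereocentre.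

Step 9
Reactants: 13 open-chain alpha-hydroxy ester with the (7R) allylic alcohol
Product: 14 methyl (2R,3R,5R)-3-(TBSO)-5-[(1E)-3-(TBDPSO)prop-1-enyl]oxolane-2-carboxylate
Conditions: PdCl2(MeCN)2 (10 mol%), THF, 0 °C
Reagents that add atoms: none
Why: Divalent palladium binds the C5=C6 alkene on the face that carries the C7 hydroxyl, the C2 hydroxyl adds to C5 on that same face (syn oxypalladation), and syn elimination of Pd(OH)Cl from C6/C7 shifts the alkene to C6=C7 and returns the catalyst, an overall syn SN2' substitution. The closest known reaction type is the PdCl2(MeCN)2-catalysed 1,3-chirality-transfer cyclisation of hydroxy-tethered allylic alcohols to 2-alkenyl oxolanes and oxanes. The oxolane ring (O1, C2, C3, C4, C5) closes in the 5-exo-trig mode, the 6-endo alternative at C6 having no leaving group to drive it. The new C5 centre is controlled by the (7R) carbinol alone: in the reactive conformer the C7 hydrogen eclipses the alkene to avoid allylic 1,3-strain, which puts the C7 oxygen, the metal and the incoming O1 on the face that gives (5R) and at the same time makes the new alkene E. The step needs facial selectivity at C5 and a clean SN2' course; the first is secured by the purchased C7 centre, the second by the four-atom tether that lets only the C2 hydroxyl reach C5, while the C2 and C3 centres and both silyl ethers are spectators. The result should be the 2,5-trans ring, which an equilibrating closure would not give selectively.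

Step 10
Reactants: 14 oxolane with both silyl ethers
Product: 15 methyl (2R,3R,5R)-3-(TBSO)-5-[(1E)-3-hydroxyprop-1-enyl]oxolane-2-carboxylate
Conditions: Bu4NF/AcOH (1:1), THF, 0 °C to rt
Reagents that add atoms: none
Why: Acetic acid-buffered fluoride cleaves the unhindered primary allylic TBDPS ether selectively (known TBDPS-over-TBS selectivity of this reagent pair), while the hindered secondary TBS ether and the methyl ester survive.

Step 11
Reactants: 15 allylic alcohol
Product: 16 methyl (2R,3R,5R)-3-(TBSO)-5-[(1E)-3-oxoprop-1-enyl]oxolane-2-carboxylate (C8 enal)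
Conditions: activated MnO2 (excess), CH2Cl2, rt
Reagents that add atoms: none
Why: MnO2 oxidises the allylic alcohol to the E enal chemoselectively under neutral conditions that do not disturb the ester, the silyl ether or C5.

**C9–C24 phosphonate**

Step 12
Reactants: 17 (R)-2-methylbutan-1-ol
Product: 18 5-{[(2R)-2-methylbutyl]sulfanyl}-1-phenyl-1H-tetrazole
Conditions: PT-SH, PPh3, DIAD, THF, 0 °C to rt
Reagents that add atoms: 1-phenyl-1H-tetrazole-5-thiol, Sc1nnnn1-c1ccccc1
Why: Mitsunobu thioetherification at the primary carbon; the adjacent stereocentre is not involved.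

Step 13
Reactants: 18 sulfide
Product: 19 5-{[(2R)-2-methylbutyl]sulfonyl}-1-phenyl-1H-tetrazole
Conditions: (NH4)6Mo7O24·4H2O (10 mol%), 30% aq. H2O2, EtOH, 0 °C to rt
Reagents that add atoms: hydrogen peroxide, OO
Why: Molybdate-catalysed peroxide oxidation takes the sulfide through the sulfoxide to the Julia–Kocienski sulfone.

Step 14
Reactants: 20 (+)-2,3-O-isopropylidene-L-threitol
Product: 21 [(4S,5S)-5-(TBSO-methyl)-2,2-dimethyl-1,3-dioxolan-4-yl]methanol
Conditions: NaH (1.0 equiv), THF, 0 °C; TBSCl (1.0 equiv), rt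
Reagents that add atoms: tert-butyldimethylsilyl chloride, CC(C)(C)[Si](C)(C)Cl
Why: Monosilylation of a symmetric diol through its sparingly soluble mono-sodium alkoxide should give the mono-ether with little bis-silylation.

Step 15
Reactants: 21 mono-TBS ether
Product: 22 (4R,5S)-5-(TBSO-methyl)-2,2-dimethyl-1,3-dioxolane-4-carbaldehyde
Conditions: (COCl)2, DMSO, CH2Cl2, −78 °C; Et3N, −78 to 0 °C
Reagents that add atoms: none
Why: Swern oxidation gives the alpha-alkoxy aldehyde; the trans-dioxolane is the more stable epimer, so the centre is secure.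

Step 16
Reactants: 22 aldehyde; 19 sulfone
Product: 23 tert-butyl{[(4S,5S)-2,2-dimethyl-5-[(1E,3R)-3-methylpent-1-enyl]-1,3-dioxolan-4-yl]methoxy}dimethylsilane
Conditions: 19, KN(SiMe3)2, DME, −60 °C; then 22, −60 °C to rt; aq. NH4Cl
Reagents that add atoms: none
Why: Julia–Kocienski olefination (addition, Smiles rearrangement, loss of SO2 and tetrazolate) should give the E C20=C21 alkene, favoured by the potassium counter-ion in DME.

Step 17
Reactants: 23 alkene
Product: 24 (2S,3S,4E,6R)-6-methyloct-4-ene-1,2,3-triol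
Conditions: TsOH·H2O (10 mol%), MeOH, rt
Reagents that add atoms: none
Why: Acid-catalysed methanolysis removes the acetal and the primary TBS ether together, so that the diol can be re-protected with fluoride-labile groups before any acid-sensitive polyene exists.

Step 18
Reactants: 24 triol
Product: 25 (2S,3S,4E,6R)-6-methyl-1,2,3-tris(triethylsilyloxy)oct-4-ene
Conditions: TESCl (3.5 equiv), imidazole, DMF, 0 °C to rt
Reagents that add atoms: triethylsilyl chloride, CC[Si](Cl)(CC)CC
Why: Exhaustive imidazole-mediated silylation of all three hydroxyls.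

Step 19
Reactants: 25 tris-TES ether
Product: 26 (2R,3S,4E,6R)-6-methyl-2,3-bis(triethylsilyloxy)oct-4-enal
Conditions: (COCl)2, DMSO, CH2Cl2, −78 to −40 °C; Et3N, −78 to 0 °C
Reagents that add atoms: none
Why: Under Swern conditions the activated sulfonium species attacks the unhindered primary TES ether and oxidises it directly to the aldehyde, while secondary TES ethers are inert at low temperature (known selective oxidative desilylation).

Step 20
Reactants: 26 aldehyde
Product: 27 (2E,4S,5S,6E,8R)-8-methyl-4,5-bis(triethylsilyloxy)deca-2,6-dienal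
Conditions: Ph3P=CHCHO (1.2 equiv), toluene, 60 °C
Reagents that add atoms: (triphenylphosphoranylidene)acetaldehyde, O=CC=P(c1ccccc1)(c1ccccc1)c1ccccc1
Why: Wittig reaction with the stabilised formylmethylene ylide gives the E enal by two-carbon homologation.

Step 21
Reactants: 28 hexa-1,5-diene-3,4-diol
Product: 29 (2E,4E)-1,6-dibromohexa-2,4-diene
Conditions: PBr3, Et2O, 0 °C to rt
Reagents that add atoms: phosphorus tribromide, BrP(Br)Br
Why: Both allylic hydroxyls are replaced with allylic transposition (SN2', with equilibration of allylic bromides) to the conjugated primary E,E dibromide, so the configuration of the diol is irrelevant.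

Step 22
Reactants: 29 dibromide
Product: 30 tetraethyl [(2E,4E)-hexa-2,4-diene-1,6-diyl]bis(phosphonate)
Conditions: P(OEt)3 (neat), 130 °C
Reagents that add atoms: triethyl phosphite, CCOP(OCC)OCC
Why: Michaelis–Arbuzov reaction at both primary allylic bromides.

Step 23
Reactants: 27 enal; 30 bisphosphonate (3 equiv)
Product: 31 diethyl [(2E,4E,6E,8E,10S,11S,12E,14R)-14-methyl-10,11-bis(triethylsilyloxy)hexadeca-2,4,6,8,12-pentaenyl]phosphonate
Conditions: 30, NaN(SiMe3)2 (1.1 equiv), THF, −78 °C; then 27 slowly, −78 °C to rt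
Reagents that add atoms: none
Why: HWE olefination with the mono-anion of the symmetric bisphosphonate in excess should stop at mono-olefination, because the adduct only collapses on warming after the aldehyde is consumed; elimination of phosphate gives the E C14=C15 bond.

**Union and end game**

Step 24
Reactants: 16 C8 enal; 31 tetraenyl phosphonate (1.2 equiv)
Product: 32 methyl (2R,3R,5R)-3-(TBSO)-5-[(1E,3E,5E,7E,9E,11E,13S,14S,15E,17R)-17-methyl-13,14-bis(triethylsilyloxy)nonadeca-1,3,5,7,9,11,15-heptaenyl]oxolane-2-carboxylate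
Conditions: 31, NaN(SiMe3)2 (1.15 equiv), THF, −78 °C, 5 min; then 16, −78 to 0 °C; dark
Reagents that add atoms: none
Why: HWE olefination of the enal with the delocalised phosphonate anion, which reacts through its alpha carbon, should form the E C8=C9 bond and complete the hexaene; brief anion generation at −78 °C limits enolisation of 16 and loss of silanolate from the anion.

Step 25
Reactants: 32 fully protected ester
Product: 33 methyl (2R,3R,5R)-3-(TBSO)-5-[(1E,3E,5E,7E,9E,11E,13S,14S,15E,17R)-13,14-dihydroxy-17-methylnonadeca-1,3,5,7,9,11,15-heptaenyl]oxolane-2-carboxylate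
Conditions: HF·pyridine, excess pyridine, THF, 0 °C; dark
Reagents that add atoms: none
Why: Pyridine-buffered HF cleaves the two secondary allylic TES ethers much faster than the hindered secondary TBS ether (known TES-over-TBS selectivity), and the buffer protects the acid-labile polyenyl carbinol.

Step 26
Reactants: 33 diol ester
Product: 34 (2R,3R,5R)-3-(TBSO)-5-[(1E,3E,5E,7E,9E,11E,13S,14S,15E,17R)-13,14-dihydroxy-17-methylnonadeca-1,3,5,7,9,11,15-heptaenyl]oxolane-2-carboxylic acid
Conditions: LiOH·H2O, THF/MeOH/H2O (3:1:1), 0 °C; cold dilute HCl to pH 4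
Reagents that add atoms: lithium hydroxide, [Li+].[OH-]
Why: The alpha-alkoxy methyl ester is saponified before the base-sensitive dione exists; C2 already has the more stable 2,3-trans arrangement, so epimerisation is not expected.

Step 27
Reactants: 34 diol acid
Product: 36 (2R,3R,5R)-3-(TBSO)-5-[(1E,3E,5E,7E,9E,11E,15E,17R)-17-methyl-13,14-dioxononadeca-1,3,5,7,9,11,15-heptaenyl]oxolane-2-carboxylic acid, via ketol 35 (not isolated)
Conditions: 2-iodoxybenzoic acid (IBX, 3 equiv), DMSO, rt; dark
Reagents that add atoms: none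
Why: IBX oxidises both allylic secondary hydroxyls, through the ketol, to the 1,2-dione without cleaving the glycol C–C bond (known behaviour of IBX toward 1,2-diols) and tolerates the free acid and the polyene at room temperature; the protected C3 oxygen is untouched and the two carbinol centres are erased.

Step 28
Reactants: 36 silylated dione acid
Product: 37 target, (2R,3R,5R)-3-hydroxy-5-[(1E,3E,5E,7E,9E,11E,15E,17R)-17-methyl-13,14-dioxononadeca-1,3,5,7,9,11,15-heptaenyl]oxolane-2-carboxylic acid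
Conditions: HF·pyridine, pyridine, THF, 0 °C to rt; dark
Reagents that add atoms: none
Why: Fluoride-mediated desilylation under weakly acidic, non-basic conditions should free the C3 hydroxyl without harming the dione, the hexaene or the acid.

**Compound list**
1 | (R)-solketal, [(4R)-2,2-dimethyl-1,3-dioxolan-4-yl]methanol | CC1(C)OC[C@@H](CO)O1 | starting material
2 | (S)-glyceraldehyde acetonide, (4S)-2,2-dimethyl-1,3-dioxolane-4-carbaldehyde | CC1(C)OC[C@@H](C=O)O1 | intermediate
3 | allyl bromide | C=CCBr | starting material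
4 | allylzinc bromide | C=CC[Zn]Br | intermediate
5 | (1R)-1-[(4S)-2,2-dimethyl-1,3-dioxolan-4-yl]but-3-en-1-ol | C=CC[C@@H](O)[C@@H]1COC(C)(C)O1 | intermediate
6 | TBS ether of 5 | C=CC[C@@H](O[Si](C)(C)C(C)(C)C)[C@@H]1COC(C)(C)O1 | intermediate
7 | (2S,3R)-3-(TBSO)hex-5-ene-1,2-diol | C=CC[C@@H](O[Si](C)(C)C(C)(C)C)[C@@H](O)CO | intermediate
8 | (2R,3R)-3-(TBSO)-2-hydroxyhex-5-enal | C=CC[C@@H](O[Si](C)(C)C(C)(C)C)[C@@H](O)C=O | intermediate
9 | (2R,3R)-3-(TBSO)-2-hydroxyhex-5-enoic acid | C=CC[C@@H](O[Si](C)(C)C(C)(C)C)[C@@H](O)C(=O)O | intermediate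
10 | methyl (2R,3R)-3-(TBSO)-2-hydroxyhex-5-enoate | C=CC[C@@H](O[Si](C)(C)C(C)(C)C)[C@@H](O)C(=O)OC | intermediate
11 | (R)-but-3-ene-1,2-diol | OC[C@H](O)C=C | starting material
12 | (2R)-1-(TBDPSO)but-3-en-2-ol | CC(C)(C)[Si](c1ccccc1)(c1ccccc1)OC[C@H](O)C=C | intermediate
13 | methyl (2R,3R,5E,7R)-3-(TBSO)-8-(TBDPSO)-2,7-dihydroxyoct-5-enoate | CC(C)(C)[Si](c1ccccc1)(c1ccccc1)OC[C@H](O)/C=C/C[C@@H](O[Si](C)(C)C(C)(C)C)[C@H](C(=O)OC)O | intermediate
14 | methyl (2R,3R,5R)-3-(TBSO)-5-[(1E)-3-(TBDPSO)prop-1-enyl]oxolane-2-carboxylate | CC(C)(C)[Si](c1ccccc1)(c1ccccc1)OC/C=C/[C@H]1C[C@@H](O[Si](C)(C)C(C)(C)C)[C@H](C(=O)OC)O1 | intermediate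
15 | methyl (2R,3R,5R)-3-(TBSO)-5-[(1E)-3-hydroxyprop-1-enyl]oxolane-2-carboxylate | OC/C=C/[C@H]1C[C@@H](O[Si](C)(C)C(C)(C)C)[C@H](C(=O)OC)O1 | intermediate
16 | methyl (2R,3R,5R)-3-(TBSO)-5-[(1E)-3-oxoprop-1-enyl]oxolane-2-carboxylate | O=C/C=C/[C@H]1C[C@@H](O[Si](C)(C)C(C)(C)C)[C@H](C(=O)OC)O1 | intermediate
17 | (R)-2-methylbutan-1-ol | CC[C@@H](C)CO | starting material
18 | 5-{[(2R)-2-methylbutyl]sulfanyl}-1-phenyl-1H-tetrazole | CC[C@@H](C)CSc1nnnn1-c1ccccc1 | intermediate
19 | 5-{[(2R)-2-methylbutyl]sulfonyl}-1-phenyl-1H-tetrazole | CC[C@@H](C)CS(=O)(=O)c1nnnn1-c1ccccc1 | intermediate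
20 | (+)-2,3-O-isopropylidene-L-threitol, [(4S,5S)-2,2-dimethyl-1,3-dioxolane-4,5-diyl]dimethanol | OC[C@@H]1OC(C)(C)O[C@H]1CO | starting material
21 | [(4S,5S)-5-(TBSO-methyl)-2,2-dimethyl-1,3-dioxolan-4-yl]methanol | CC(C)(C)[Si](C)(C)OC[C@@H]1OC(C)(C)O[C@H]1CO | intermediate
22 | (4R,5S)-5-(TBSO-methyl)-2,2-dimethyl-1,3-dioxolane-4-carbaldehyde | CC(C)(C)[Si](C)(C)OC[C@@H]1OC(C)(C)O[C@H]1C=O | intermediate
23 | tert-butyl{[(4S,5S)-2,2-dimethyl-5-[(1E,3R)-3-methylpent-1-enyl]-1,3-dioxolan-4-yl]methoxy}dimethylsilane | CC[C@@H](C)/C=C/[C@@H]1OC(C)(C)O[C@H]1CO[Si](C)(C)C(C)(C)C | intermediate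
24 | (2S,3S,4E,6R)-6-methyloct-4-ene-1,2,3-triol | CC[C@@H](C)/C=C/[C@H](O)[C@@H](O)CO | intermediate
25 | (2S,3S,4E,6R)-6-methyl-1,2,3-tris(triethylsilyloxy)oct-4-ene | CC[C@@H](C)/C=C/[C@H](O[Si](CC)(CC)CC)[C@@H](O[Si](CC)(CC)CC)CO[Si](CC)(CC)CC | intermediate
26 | (2R,3S,4E,6R)-6-methyl-2,3-bis(triethylsilyloxy)oct-4-enal | CC[C@@H](C)/C=C/[C@H](O[Si](CC)(CC)CC)[C@@H](O[Si](CC)(CC)CC)C=O | intermediate
27 | (2E,4S,5S,6E,8R)-8-methyl-4,5-bis(triethylsilyloxy)deca-2,6-dienal | CC[C@@H](C)/C=C/[C@H](O[Si](CC)(CC)CC)[C@@H](O[Si](CC)(CC)CC)/C=C/C=O | intermediate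
28 | hexa-1,5-diene-3,4-diol (commercial mixture of racemic and meso forms; both centres are lost in step 21) | C=CC(O)C(O)C=C | starting material
29 | (2E,4E)-1,6-dibromohexa-2,4-diene | BrC/C=C/C=C/CBr | intermediate
30 | tetraethyl [(2E,4E)-hexa-2,4-diene-1,6-diyl]bis(phosphonate) | CCOP(=O)(OCC)C/C=C/C=C/CP(=O)(OCC)OCC | intermediate
31 | diethyl [(2E,4E,6E,8E,10S,11S,12E,14R)-14-methyl-10,11-bis(triethylsilyloxy)hexadeca-2,4,6,8,12-pentaenyl]phosphonate | CC[C@@H](C)/C=C/[C@H](O[Si](CC)(CC)CC)[C@@H](O[Si](CC)(CC)CC)/C=C/C=C/C=C/C=C/CP(=O)(OCC)OCC | intermediate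
32 | methyl (2R,3R,5R)-3-(TBSO)-5-[(1E,3E,5E,7E,9E,11E,13S,14S,15E,17R)-17-methyl-13,14-bis(triethylsilyloxy)nonadeca-1,3,5,7,9,11,15-heptaenyl]oxolane-2-carboxylate | CC[C@@H](C)/C=C/[C@H](O[Si](CC)(CC)CC)[C@@H](O[Si](CC)(CC)CC)/C=C/C=C/C=C/C=C/C=C/C=C/[C@H]1C[C@@H](O[Si](C)(C)C(C)(C)C)[C@H](C(=O)OC)O1 | intermediate
33 | 13,14-diol methyl ester (32 without the two TES groups) | CC[C@@H](C)/C=C/[C@H](O)[C@@H](O)/C=C/C=C/C=C/C=C/C=C/C=C/[C@H]1C[C@@H](O[Si](C)(C)C(C)(C)C)[C@H](C(=O)OC)O1 | intermediate
34 | 13,14-diol carboxylic acid with the C3 TBS ether | CC[C@@H](C)/C=C/[C@H](O)[C@@H](O)/C=C/C=C/C=C/C=C/C=C/C=C/[C@H]1C[C@@H](O[Si](C)(C)C(C)(C)C)[C@H](C(=O)O)O1 | intermediate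
35 | ketol: C18 ketone, (19S) carbinol, C3 TBS ether, free acid (drawn as this regioisomer; the 19-oxo isomer would behave alike) | CC[C@@H](C)/C=C/[C@H](O)C(=O)/C=C/C=C/C=C/C=C/C=C/C=C/[C@H]1C[C@@H](O[Si](C)(C)C(C)(C)C)[C@H](C(=O)O)O1 | intermediate
36 | (2R,3R,5R)-3-(TBSO)-5-[(1E,3E,5E,7E,9E,11E,15E,17R)-17-methyl-13,14-dioxononadeca-1,3,5,7,9,11,15-heptaenyl]oxolane-2-carboxylic acid | CC[C@@H](C)/C=C/C(=O)C(=O)/C=C/C=C/C=C/C=C/C=C/C=C/[C@H]1C[C@@H](O[Si](C)(C)C(C)(C)C)[C@H](C(=O)O)O1 | intermediate
37 | CNP0156165.1, (2R,3R,5R)-3-hydroxy-5-[(1E,3E,5E,7E,9E,11E,15E,17R)-17-methyl-13,14-dioxononadeca-1,3,5,7,9,11,15-heptaenyl]oxolane-2-carboxylic acid | CC[C@@H](C)/C=C/C(=O)C(=O)/C=C/C=C/C=C/C=C/C=C/C=C/[C@H]1C[C@@H](O)[C@H](C(=O)O)O1 | target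

**Totals**
Total step count: 28.
Longest linear sequence: 15 steps (steps 1–6, 8–11 and 24–28, from (R)-solketal).

**Steps most likely to fail**

Step 9. What may go wrong: erosion of the chirality transfer if the oxypalladation becomes reversible or the allylic alcohol ionises; slow attack by the weakly nucleophilic alpha-hydroxy ester oxygen; loss of a silyl ether to the Lewis-acidic metal. The fallback sets out from 12 and 10 and comes back at 14. Methyl chloroformate and pyridine convert 12 into (2R)-1-(TBDPSO)but-3-en-2-yl methyl carbonate F1. Cross-metathesis of F1 with 10 under the conditions of step 8 gives methyl (2R,3R,5E,7R)-3-(TBSO)-8-(TBDPSO)-2-hydroxy-7-[(methoxycarbonyl)oxy]oct-5-enoate F2. Zerovalent palladium (Pd2(dba)3, PPh3, THF, rt) then ionises the carbonate with inversion, and the C2 hydroxyl closes on C5 of the allylpalladium intermediate anti to the metal. This Tsuji–Trost allylic etherification proceeds with net retention and should give the same (5R), E product 14.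

Step 24. What may go wrong: vinylogous elimination of triethylsilanolate from the delocalised tetraenyl phosphonate anion before it meets the enal; competing deprotonation of 16; E/Z scrambling at the new C8=C9 bond. The fallback sets out from 27 and 16 and comes back at 32; it joins the halves by cross-coupling, with no carbanion. Wittig homologation of 27 with Ph3P=CHCHO gives (2E,4E,6S,7S,8E,10R)-10-methyl-6,7-bis(triethylsilyloxy)dodeca-2,4,8-trienal F3. Takai olefination (CrCl2, CHI3, THF) turns it into (1E,3E,5E,7S,8S,9E,11R)-1-iodo-11-methyl-7,8-bis(triethylsilyloxy)trideca-1,3,5,9-tetraene F4. Stille coupling of F4 with an excess of commercial (E)-1,2-bis(tributylstannyl)ethene (PdCl2(MeCN)2, DMF, rt) gives tributyl[(1E,3E,5E,7E,9S,10S,11E,13R)-13-methyl-9,10-bis(triethylsilyloxy)pentadeca-1,3,5,7,11-pentaenyl]stannane F5. Takai olefination of 16 gives methyl (2R,3R,5R)-3-(TBSO)-5-[(1E,3E)-4-iodobuta-1,3-dienyl]oxolane-2-carboxylate F6. A second Stille coupling of F5 with F6 (Pd2(dba)3, AsPh3, DMF, rt) forms the C9–C10 bond and gives 32.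

Step 27. What may go wrong: oxidative cleavage of the C18–C19 glycol bond; stalling at the ketol; isomerisation or degradation of the hexaene in the presence of the free acid. The fallback sets out from 33 and comes back at 37; it oxidises before the ester is cleaved. The diol ester 33 is oxidised with trifluoroacetic anhydride-activated DMSO and Et3N at −78 °C (the Swern variant established for 1,2-diols to 1,2-diones) to methyl (2R,3R,5R)-3-(TBSO)-5-[(1E,3E,5E,7E,9E,11E,15E,17R)-17-methyl-13,14-dioxononadeca-1,3,5,7,9,11,15-heptaenyl]oxolane-2-carboxylate F7. HF·pyridine gives the corresponding methyl (2R,3R,5R)-3-hydroxy oxolane-2-carboxylate F8. Pig liver esterase in pH 7 phosphate buffer with a little DMSO then hydrolyses the methyl ester to 37 without base.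

Further compounds
F1 | step 9 | (2R)-1-(TBDPSO)but-3-en-2-yl methyl carbonate | CC(C)(C)[Si](c1ccccc1)(c1ccccc1)OC[C@H](OC(=O)OC)C=C
F2 | step 9 | methyl (2R,3R,5E,7R)-3-(TBSO)-8-(TBDPSO)-2-hydroxy-7-[(methoxycarbonyl)oxy]oct-5-enoate | CC(C)(C)[Si](c1ccccc1)(c1ccccc1)OC[C@H](OC(=O)OC)/C=C/C[C@@H](O[Si](C)(C)C(C)(C)C)[C@H](C(=O)OC)O
F3 | step 24 | (2E,4E,6S,7S,8E,10R)-10-methyl-6,7-bis(triethylsilyloxy)dodeca-2,4,8-trienal | CC[C@@H](C)/C=C/[C@H](O[Si](CC)(CC)CC)[C@@H](O[Si](CC)(CC)CC)/C=C/C=C/C=O
F4 | step 24 | (1E,3E,5E,7S,8S,9E,11R)-1-iodo-11-methyl-7,8-bis(triethylsilyloxy)trideca-1,3,5,9-tetraene | CC[C@@H](C)/C=C/[C@H](O[Si](CC)(CC)CC)[C@@H](O[Si](CC)(CC)CC)/C=C/C=C/C=C/I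
F5 | step 24 | tributyl[(1E,3E,5E,7E,9S,10S,11E,13R)-13-methyl-9,10-bis(triethylsilyloxy)pentadeca-1,3,5,7,11-pentaenyl]stannane | CC[C@@H](C)/C=C/[C@H](O[Si](CC)(CC)CC)[C@@H](O[Si](CC)(CC)CC)/C=C/C=C/C=C/C=C/[Sn](CCCC)(CCCC)CCCC
F6 | step 24 | methyl (2R,3R,5R)-3-(TBSO)-5-[(1E,3E)-4-iodobuta-1,3-dienyl]oxolane-2-carboxylate | I/C=C/C=C/[C@H]1C[C@@H](O[Si](C)(C)C(C)(C)C)[C@H](C(=O)OC)O1
F7 | step 27 | methyl (2R,3R,5R)-3-(TBSO)-5-[(1E,3E,5E,7E,9E,11E,15E,17R)-17-methyl-13,14-dioxononadeca-1,3,5,7,9,11,15-heptaenyl]oxolane-2-carboxylate | CC[C@@H](C)/C=C/C(=O)C(=O)/C=C/C=C/C=C/C=C/C=C/C=C/[C@H]1C[C@@H](O[Si](C)(C)C(C)(C)C)[C@H](C(=O)OC)O1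
F8 | step 27 | methyl (2R,3R,5R)-3-hydroxy-5-[(1E,3E,5E,7E,9E,11E,15E,17R)-17-methyl-13,14-dioxononadeca-1,3,5,7,9,11,15-heptaenyl]oxolane-2-carboxylate | CC[C@@H](C)/C=C/C(=O)C(=O)/C=C/C=C/C=C/C=C/C=C/C=C/[C@H]1C[C@@H](O)[C@H](C(=O)OC)O1
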